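The leftover in the south-west run at 8.00 min, what neither starting material nor mono adduct accounts for, is 16.0%; read as double product, it is less than the 70.3% of mono adduct. Coupling partner is fed into stirred starting material, and three new flasks are to be judged.

| setting | north-west | east | south-west | noon | summer | midnight |
|---|---|---|---|---|---|---|
| starting material | 0.055 M | 0.055 M | 0.055 M | 0.055 M | 0.055 M | 0.055 M |
| coupling partner | 0.040 M (fed, over 4.0 min) | 0.070 M (fed, over 4.0 min) | 0.093 M (fed, over 4.0 min) | 0.0990 M (fed, over 4.0 min) | 0.0440 M (fed, over 4.0 min) | 0.0660 M (fed, over 4.0 min) |
| remark | run made earlier | run made earlier | run made earlier |  |  |  |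
| time |  |  |  | 10 min | 10 min | 10 min |

- north-west (time / min: mono adduct / %, starting material / %): 1.33: 6.3, 96.6; 3.00: 16.1, 82.2; 4.00: 27.7, 71.1; 6.00: 41.4, 56.4; 8.00: 45.9, 49.2
- east (time / min: mono adduct / %, starting material / %): 1.33: 7.9, 92.5; 3.00: 29.0, 70.1; 4.00: 43.5, 55.8; 6.00: 58.5, 36.4; 8.00: 67.2, 26.9
- south-west (time / min: mono adduct / %, starting material / %): 1.33: 10.2, 91.0; 3.00: 37.0, 64.3; 4.00: 53.3, 46.9; 6.00: 65.4, 25.3; 8.00: 70.3, 13.7

(each reading ± 1 percentage point)

* which of the two there is more of at the end, noon (mono adduct / double product)
* which of the two there is more of at the end, summer (mono adduct / double product)
* which of the two there is more of at the end, midnight (mono adduct / double product)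
* how much mono adduct is there at the end, in percent of the starting material charged: noon
* how much mono adduct is there at the end, in percent of the starting material charged: summer
* how much mono adduct is there at the end, in percent of the starting material charged: midnight

This reckoning rests on a ceiling. If each mono adduct takes one coupling partner, mono adduct cannot pass the charge of coupling partner over the charge of starting material, nor the whole starting material. That ceiling is 80.0% in summer, where coupling partner is the limiting reagent, and 100% in midnight and noon. The north-west run reached 63.1% of its ceiling by 8.00 min. The same fraction gives summer 50.5% by then, so summer should end between that and its ceiling. Noon and midnight lie near runs where mono adduct leads, so mono adduct should lead there too.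

The forecast gives 70% for noon, 54% for summer and 68% for midnight, stepping each new run from the nearest known run, and concludes: “Mono adduct dominates in all three.”

The flasks give, in that order, 72.0%, 55.2% and 67.8% of mono adduct, against 19.9%, 4.38% and 9.65% of double product, so the forecast stands.

    starting material + coupling partner → mono adduct + by-product (k = 0.0970 L mol⁻¹ s⁻¹)
    coupling partner + mono adduct ⇌ double product + by-product (K = 2.60, k = 0.0150 L mol⁻¹ s⁻¹)

With summer's charge of coupling partner in place of its own, noon holds 55.2% of mono adduct instead of 72.0%; that difference in concentration of coupling partner is the main reason. Summer's mono adduct stands below its ceiling of 80.0%, with 20.1% of its coupling partner still free at 10.0 min. For noon's mono adduct to move by 6 points, the other amounts and the time held, its coupling partner would have to go down to about 0.0615 M or up to about 0.134 M.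

A flask like summer with 0.026 M of coupling partner has a ceiling of 47.3%, so at least 52.7% of the starting material must stay unconverted to mono adduct or beyond. It gives 37.3% of mono adduct, with 61.1% of starting material left.

The numbers in the tables stem from a simulated flask for substances that don't exist, noise included.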